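## Retrosynthetic overview

1. Cembrane numbering is used. C1 and C2 are the ring-fusion carbons of the γ-lactone (oxygen on C2), C3 and C4 are the oxirane carbons (C18 methyl on C4), C14 is the acetoxy carbon, and C15–C17 form the acrylate unit.
2. Enabling feature: the C3–C4 bond belongs to both the oxirane and the 14-membered carbocycle. C4 carries a methyl group (retron of a methyl ketone), and C3 is the exocyclic CH2 of a 5-substituted butanolide (site for a sulfonium group). C3–C4 is therefore cut as ketone plus sulfonium ylide, and one macrocyclising Corey–Chaykovsky-type epoxidation closes both rings and sets C3 and C4.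
3. The seco compound is cut at C1–C14 by trans-selective conjugate addition of a dithiane anion to (S)-5-(trityloxymethyl)butenolide, which brings C2 and relays it to C1. It is also cut at C13–C14 by dithiane alkylation with a C4–C13 allylic bromide from (E)-geranylacetone, which brings both E-alkenes and the C4 ketone.
4. C14 is set by CBS reduction of the unmasked ketone. The C17 methylene and the acetate follow the key step.
5. Ring order: γ-lactone (from the chiral pool), then the 14-membered carbocycle and the oxirane together.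

Key step: step 12

Remark: (E)-geranylacetone is taken as the commercial single E isomer. The CIP label at C1 changes between compounds only because the ranking of its neighbours changes, not because the centre is inverted.

## Route

Step 1
Reactants: 1 (E)-geranylacetone
Product: 2 2-[(3E)-4,8-dimethylnona-3,7-dien-1-yl]-2-methyl-1,3-dioxolane
Conditions: HOCH2CH2OH, pyridinium p-toluenesulfonate (cat.), toluene, reflux, Dean–Stark
Reagents that add atoms: ethylene glycol, OCCO
Why: Acid-catalysed ketalisation with azeotropic water removal masks the future C4 ketone against the organolithium steps, and the weak acid leaves the E-alkene untouched.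

Step 2
Reactants: 2 dioxolane of geranylacetone
Product: 3 (2E,6E)-2,6-dimethyl-9-(2-methyl-1,3-dioxolan-2-yl)nona-2,6-dien-1-ol
Conditions: SeO2 (cat.), t-BuOOH, salicylic acid (cat.), CH2Cl2, 0 °C to rt
Reagents that add atoms: tert-butyl hydroperoxide, CC(C)(C)OO
Why: Catalytic Riley allylic oxidation (ene reaction, then [2,3]-shift) should attack the accessible terminal isopropylidene group and oxidise its E-methyl group, which fixes the C11=C12 geometry and creates C13 as a handle.

Step 3
Reactants: 3 allylic alcohol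
Product: 4 2-[(3E,7E)-9-bromo-4,8-dimethylnona-3,7-dien-1-yl]-2-methyl-1,3-dioxolane
Conditions: CBr4, PPh3, CH2Cl2, 0 °C
Reagents that add atoms: carbon tetrabromide, BrC(Br)(Br)Br
Why: The Appel reaction converts the primary allylic alcohol into the bromide under neutral conditions without allylic shift or loss of the ketal.

Step 4
Reactants: 5 1,3-dithiane; 4 allylic bromide
Product: 7 2-[(2E,6E)-2,6-dimethyl-9-(2-methyl-1,3-dioxolan-2-yl)nona-2,6-dien-1-yl]-1,3-dithiane, via 2-lithio-1,3-dithiane 6 (not isolated)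
Conditions: n-BuLi, THF, −30 °C; then 4, −78 °C to 0 °C
Reagents that add atoms: none
Why: Corey–Seebach alkylation of the acyl-anion equivalent with a primary allylic bromide proceeds by direct SN2 attack and forms C13–C14 with the E geometry retained.

Step 5
Reactants: 8 (S)-5-(hydroxymethyl)furan-2(5H)-one
Product: 9 (S)-5-(trityloxymethyl)furan-2(5H)-one
Conditions: Ph3CCl, pyridine, 4-(dimethylamino)pyridine (cat.), CH2Cl2, rt
Reagents that add atoms: trityl chloride, ClC(c1ccccc1)(c1ccccc1)c1ccccc1
Why: Tritylation of the primary alcohol installs an acid-labile group whose bulk shields one face of the butenolide, and C2 of the target is already present with the S configuration.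

Step 6
Reactants: 7 substituted dithiane; 9 trityl butenolide
Product: 12 (4S,5S)-4-{2-[(2E,6E)-2,6-dimethyl-9-(2-methyl-1,3-dioxolan-2-yl)nona-2,6-dien-1-yl]-1,3-dithian-2-yl}-5-(trityloxymethyl)oxolan-2-one, via lithiated dithiane 10 (not isolated), via lithium enolate 11 (not isolated)
Conditions: 7, n-BuLi, THF, −25 °C; HMPA, −78 °C; then 9, −78 °C; sat. aq NH4Cl
Reagents that add atoms: none
Why: Conjugate addition of a lithiated 1,3-dithiane to a butenolide is favoured over 1,2-addition in THF/HMPA (solvent-separated ion pair), and the trityloxymethyl group on C2 blocks its own face so that C1–C14 forms trans to it and sets C1.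

Step 7
Reactants: 12 dithiane lactone
Product: 13 (4S,5S)-4-[(3E,7E)-3,7-dimethyl-10-(2-methyl-1,3-dioxolan-2-yl)deca-3,7-dienoyl]-5-(trityloxymethyl)oxolan-2-one
Conditions: MeI, CaCO3, MeCN/H2O 9:1, 40 °C
Reagents that add atoms: water, O
Why: Alkylative dithiane hydrolysis under carbonate buffer unmasks the C14 ketone in a neutral medium that should spare the dioxolane, the trityl ether and the β,γ-position of the C11=C12 alkene.

Step 8
Reactants: 13 C14 ketone
Product: 14 (4R,5S)-4-[(1S,3E,7E)-1-hydroxy-3,7-dimethyl-10-(2-methyl-1,3-dioxolan-2-yl)deca-3,7-dien-1-yl]-5-(trityloxymethyl)oxolan-2-one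
Conditions: (R)-2-methyl-CBS-oxazaborolidine [(R)-1-methyl-3,3-diphenyltetrahydropyrrolo[1,2-c][1,3,2]oxazaborole] (0.5 equiv), BH3·SMe2, THF, −40 °C; MeOH
Reagents that add atoms: none
Why: In the Corey–Bakshi–Shibata reduction the catalyst treats the branched C1 side as large and the C13 methylene as small, so hydride is delivered under reagent control to give the 14S carbinol, while lactone, ketal and trisubstituted alkenes react much more slowly with borane at this temperature.

Step 9
Reactants: 14 C14 alcohol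
Product: 15 (4S,5S)-4-[(1S,3E,7E)-1-(tert-butyldimethylsilyloxy)-3,7-dimethyl-10-(2-methyl-1,3-dioxolan-2-yl)deca-3,7-dien-1-yl]-5-(trityloxymethyl)oxolan-2-one
Conditions: TBSOTf, 2,6-lutidine, CH2Cl2, −78 °C
Reagents that add atoms: tert-butyldimethylsilyl triflate, CC(C)(C)[Si](C)(C)OS(=O)(=O)C(F)(F)F
Why: Silylation of the hindered secondary alcohol with the silyl triflate blocks translactonisation onto C14 and gives a group that withstands the later amide bases, which an acetate would not.

Step 10
Reactants: 15 fully protected lactone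
Product: 16 (4S,5S)-4-[(1S,3E,7E)-1-(tert-butyldimethylsilyloxy)-3,7-dimethyl-11-oxododeca-3,7-dien-1-yl]-5-(hydroxymethyl)oxolan-2-one
Conditions: AcOH/THF/H2O 3:1:1, 45 °C
Reagents that add atoms: water, O
Why: Mild aqueous acid solvolyses the trityl ether and hydrolyses the dioxolane in one operation, while the hindered secondary TBS ether is cleaved far more slowly.

Step 11
Reactants: 16 hydroxy ketone
Product: 18 {[(2S,3S)-3-[(1S,3E,7E)-1-(tert-butyldimethylsilyloxy)-3,7-dimethyl-11-oxododeca-3,7-dien-1-yl]-5-oxooxolan-2-yl]methyl}diphenylsulfonium triflate, via primary triflate 17 (not isolated)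
Conditions: Tf2O, 2,6-di-tert-butyl-4-methylpyridine, CH2Cl2, −78 °C; then Ph2S (excess), −78 °C to 35 °C
Reagents that add atoms: triflic anhydride, O=S(=O)(OS(=O)(=O)C(F)(F)F)C(F)(F)F; diphenyl sulfide, c1ccc(cc1)Sc1ccccc1
Why: O-triflation of the only free hydroxyl and SN2 S-alkylation of diphenyl sulfide is the known preparation of alkyldiphenylsulfonium triflates, also from β-heteroatom-substituted primary triflates, and the hindered pyridine cannot compete as a nucleophile.

Step 12
Reactants: 18 sulfonium triflate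
Product: 21 (1S,2S,3R,4R,14S,7E,11E)-14-(tert-butyldimethylsilyloxy)-3,4-epoxycembra-7,11-dien-16,2-olide, via sulfonium ylide 19 (not isolated), via betaine 20 (not isolated)
Conditions: KN(SiMe3)2 (1.05 equiv), THF (0.5 mM in 18), −78 °C to −10 °C
Reagents that add atoms: none
Why: Proposed new method: KN(SiMe3)2 removes a C3 proton of 18 (flanked by Ph2S+ and the C2–O dipole and far more acidic than the ketone, lactone or silyl ether sites), ylide 19 adds to the C4 methyl ketone at the other chain end, and betaine 20 expels Ph2S, so one operation forges the C3–C4 bond, the carbocycle, the oxirane and both oxirane stereocentres. The closest known reaction types are the Corey–Chaykovsky epoxidation of ketones with diphenylsulfonium alkylides, its intramolecular form for five- to seven-membered rings, and the epoxy-annulations of vinylsulfonium salts, which run through the same β-oxygenated ylides; only the 14-membered ring size is new. The carbocycle closes 14-exo-trig (C3 onto C4=O) and the oxirane 3-exo-tet (C4–O− onto C3 with inversion, S+ and O− antiperiplanar). C3 is controlled by C2: allylic-type strain places C2–H next to the bulky SPh2 group, the ketone (tethered through C1) bonds anti to the C1–C2 bond, sulfur ends anti to the lactone oxygen, and its displacement puts the oxirane oxygen syn to that oxygen (3R). C4 is controlled by the tether: only the betaine whose antiperiplanar rotamer keeps C2–C3–C4–C5 extended, as the two E-alkenes and the trans-lactone demand, should collapse easily, which gives the trans oxirane (4R). The step needs ylide formation without enolisation, ring closure ahead of intermolecular attack, and tolerance of E1cB loss of the C2 carboxylate; these are secured by the acidity gap, the phenyl groups on sulfur (no other α-hydrogen), high dilution, the postponed acrylate methylene, the non-nucleophilic amine by-product, and the fact that an expelled carboxylate stays tethered and re-adds 5-exo-trig to the alkenylsulfonium to restore 19.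

Step 13
Reactants: 21 macrocyclic epoxy lactone
Product: 25 (1S,2S,3R,4R,14S,7E,11E)-14-(tert-butyldimethylsilyloxy)-3,4-epoxycembra-7,11,15(17)-trien-16,2-olide, via lithium enolate 22 (not isolated), via Mannich base 23 (not isolated), via methiodide 24 (not isolated)
Conditions: LiN(iPr)2, THF, −78 °C; CH2=NMe2+ I−, −78 °C to rt; then MeI, THF, rt; then aq NaHCO3, CH2Cl2, rt
Reagents that add atoms: Eschenmoser's salt, C=[N+](C)C.[I-]
Why: Eschenmoser methylenation (enolate Mannich reaction, quaternisation, Hofmann-type elimination) is the standard way to an α-methylene-γ-lactone, and C15 is the only enolisable site while the oxirane is inert to the amide base at low temperature.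

Step 14
Reactants: 25 silyl ether
Product: 26 (1R,2S,3R,4R,14S,7E,11E)-3,4-epoxy-14-hydroxycembra-7,11,15(17)-trien-16,2-olide
Conditions: Bu4NF, AcOH (1:1), THF, 0 °C to rt
Reagents that add atoms: none
Why: Fluoride desilylation buffered with acetic acid frees the C14 hydroxyl without forming an alkoxide that could translactonise or open the oxirane.

Step 15
Reactants: 26 C14 alcohol
Product: 27 CNP0294029.1 [(1R,2S,3R,4R,14S,7E,11E)-14-acetoxy-3,4-epoxycembra-7,11,15(17)-trien-16,2-olide]
Conditions: Ac2O, pyridine, 4-(dimethylamino)pyridine (cat.), CH2Cl2, 0 °C to rt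
Reagents that add atoms: acetic anhydride, CC(=O)OC(C)=O
Why: Nucleophile-catalysed acetylation of the only hydroxyl proceeds with retention at C14 and leaves the oxirane and the acrylate untouched.

## Compound list

1 | (E)-geranylacetone, (5E)-6,10-dimethylundeca-5,9-dien-2-one | CC(C)=CCC/C(C)=C/CCC(C)=O | starting material
2 | 2-[(3E)-4,8-dimethylnona-3,7-dien-1-yl]-2-methyl-1,3-dioxolane | CC(C)=CCC/C(C)=C/CCC1(C)OCCO1 | intermediate
3 | (2E,6E)-2,6-dimethyl-9-(2-methyl-1,3-dioxolan-2-yl)nona-2,6-dien-1-ol | OC/C(C)=C/CC/C(C)=C/CCC1(C)OCCO1 | intermediate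
4 | 2-[(3E,7E)-9-bromo-4,8-dimethylnona-3,7-dien-1-yl]-2-methyl-1,3-dioxolane | BrC/C(C)=C/CC/C(C)=C/CCC1(C)OCCO1 | intermediate
5 | 1,3-dithiane | C1CSCSC1 | starting material
6 | 2-lithio-1,3-dithiane | [Li]C1SCCCS1 | intermediate
7 | 2-[(2E,6E)-2,6-dimethyl-9-(2-methyl-1,3-dioxolan-2-yl)nona-2,6-dien-1-yl]-1,3-dithiane | S1CCCSC1C/C(C)=C/CC/C(C)=C/CCC1(C)OCCO1 | intermediate
8 | (S)-5-(hydroxymethyl)furan-2(5H)-one | O=C1C=C[C@@H](CO)O1 | starting material
9 | (S)-5-(trityloxymethyl)furan-2(5H)-one | O=C1C=C[C@@H](COC(c2ccccc2)(c2ccccc2)c2ccccc2)O1 | intermediate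
10 | 2-lithio derivative of 7 | [Li]C1(C/C(C)=C/CC/C(C)=C/CCC2(C)OCCO2)SCCCS1 | intermediate
11 | lithium enolate of 12 | [Li]OC1=C[C@H](C2(C/C(C)=C/CC/C(C)=C/CCC3(C)OCCO3)SCCCS2)[C@@H](COC(c2ccccc2)(c2ccccc2)c2ccccc2)O1 | intermediate
12 | (4S,5S)-trans dithiane lactone (C1–C14 adduct) | O=C1C[C@H](C2(C/C(C)=C/CC/C(C)=C/CCC3(C)OCCO3)SCCCS2)[C@@H](COC(c2ccccc2)(c2ccccc2)c2ccccc2)O1 | intermediate
13 | (4S,5S)-4-[(3E,7E)-3,7-dimethyl-10-(2-methyl-1,3-dioxolan-2-yl)deca-3,7-dienoyl]-5-(trityloxymethyl)oxolan-2-one | O=C1C[C@H](C(=O)C/C(C)=C/CC/C(C)=C/CCC2(C)OCCO2)[C@@H](COC(c2ccccc2)(c2ccccc2)c2ccccc2)O1 | intermediate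
14 | (4R,5S)-lactone with (1S)-carbinol (14S alcohol) | O=C1C[C@H]([C@@H](O)C/C(C)=C/CC/C(C)=C/CCC2(C)OCCO2)[C@@H](COC(c2ccccc2)(c2ccccc2)c2ccccc2)O1 | intermediate
15 | TBS ether of 14 | O=C1C[C@H]([C@@H](O[Si](C)(C)C(C)(C)C)C/C(C)=C/CC/C(C)=C/CCC2(C)OCCO2)[C@@H](COC(c2ccccc2)(c2ccccc2)c2ccccc2)O1 | intermediate
16 | (4S,5S)-4-[(1S,3E,7E)-1-(tert-butyldimethylsilyloxy)-3,7-dimethyl-11-oxododeca-3,7-dien-1-yl]-5-(hydroxymethyl)oxolan-2-one | O=C1C[C@H]([C@@H](O[Si](C)(C)C(C)(C)C)C/C(C)=C/CC/C(C)=C/CCC(C)=O)[C@@H](CO)O1 | intermediate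
17 | primary triflate of 16 | O=C1C[C@H]([C@@H](O[Si](C)(C)C(C)(C)C)C/C(C)=C/CC/C(C)=C/CCC(C)=O)[C@@H](COS(=O)(=O)C(F)(F)F)O1 | intermediate
18 | C3 diphenylsulfonium triflate | O=C1C[C@H]([C@@H](O[Si](C)(C)C(C)(C)C)C/C(C)=C/CC/C(C)=C/CCC(C)=O)[C@@H](C[S+](c2ccccc2)c2ccccc2)O1.[O-]S(=O)(=O)C(F)(F)F | intermediate
19 | C3 diphenylsulfonium ylide | O=C1C[C@H]([C@@H](O[Si](C)(C)C(C)(C)C)C/C(C)=C/CC/C(C)=C/CCC(C)=O)[C@@H]([CH-][S+](c2ccccc2)c2ccccc2)O1 | intermediate
20 | macrocyclic betaine (C4 alkoxide, C3 sulfonium) | C1C(=O)O[C@H]2[C@H]1[C@@H](O[Si](C)(C)C(C)(C)C)C/C(C)=C/CC/C(C)=C/CC[C@@](C)([O-])[C@H]2[S+](c1ccccc1)c1ccccc1 | intermediate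
21 | (1S,2S,3R,4R,14S,7E,11E)-14-(tert-butyldimethylsilyloxy)-3,4-epoxycembra-7,11-dien-16,2-olide | C1C(=O)O[C@H]2[C@H]1[C@@H](O[Si](C)(C)C(C)(C)C)C/C(C)=C/CC/C(C)=C/CC[C@@]1(C)O[C@H]21 | intermediate
22 | lithium enolate of 21 | C1=C(O[Li])O[C@H]2[C@H]1[C@@H](O[Si](C)(C)C(C)(C)C)C/C(C)=C/CC/C(C)=C/CC[C@@]1(C)O[C@H]21 | intermediate
23 | (15R)-15-(dimethylaminomethyl) lactone, aminomethyl trans to the C1 side chain | CN(C)C[C@@H]1C(=O)O[C@H]2[C@H]1[C@@H](O[Si](C)(C)C(C)(C)C)C/C(C)=C/CC/C(C)=C/CC[C@@]1(C)O[C@H]21 | intermediate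
24 | methiodide of 23 | C[N+](C)(C)C[C@@H]1C(=O)O[C@H]2[C@H]1[C@@H](O[Si](C)(C)C(C)(C)C)C/C(C)=C/CC/C(C)=C/CC[C@@]1(C)O[C@H]21.[I-] | intermediate
25 | (1S,2S,3R,4R,14S,7E,11E)-14-(tert-butyldimethylsilyloxy)-3,4-epoxycembra-7,11,15(17)-trien-16,2-olide | C=C1C(=O)O[C@H]2[C@H]1[C@@H](O[Si](C)(C)C(C)(C)C)C/C(C)=C/CC/C(C)=C/CC[C@@]1(C)O[C@H]21 | intermediate
26 | (1R,2S,3R,4R,14S,7E,11E)-3,4-epoxy-14-hydroxycembra-7,11,15(17)-trien-16,2-olide | C=C1C(=O)O[C@H]2[C@H]1[C@@H](O)C/C(C)=C/CC/C(C)=C/CC[C@@]1(C)O[C@H]21 | intermediate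
27 | CNP0294029.1, (1R,2S,3R,4R,14S,7E,11E)-14-acetoxy-3,4-epoxycembra-7,11,15(17)-trien-16,2-olide | C=C1C(=O)O[C@H]2[C@H]1[C@@H](OC(C)=O)C/C(C)=C/CC/C(C)=C/CC[C@@]1(C)O[C@H]21 | target

## Step count and risks

Total step count: 15. Longest linear sequence: 14 (steps 1–4 and 6–15).

**1. Step 12 (labelled step).**
- What may go wrong: the ylide may be lost to elimination or intermolecular attack before the slow 14-membered closure. C2 may erode through reversible carboxylate expulsion. Facial selectivity at C3 or C4 may be poor.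
- Fallback (known chemistry, same C3–C4 bond): it sets out from 16 and comes back at 21. Dess–Martin oxidation of the primary alcohol should give the keto aldehyde F1. Slow addition of this to low-valent titanium (TiCl3(DME)1.5, Zn–Cu couple, DME, 25 °C, stopped at the pinacol stage) should close the carbocycle to the 3,4-diol F2. Felkin–Anh attack at the C3 aldehyde should place the C3 hydroxyl anti to the lactone oxygen. MsCl/pyridine should sulfonylate only the secondary C3 hydroxyl to give the mesylate F3. NaH in THF then closes the oxirane with inversion at C3 and rejoins the route at 21.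

**2. Step 6.**
- What may go wrong: the hindered, basic tertiary carbanion may add 1,2 or deprotonate the butenolide at its γ-position, with loss of the trityloxy group or of C2 integrity.
- Fallback: it sets out from 9 and 3 and comes back at 13. CH2=CHMgBr/CuBr·SMe2/Me3SiCl (THF, −78 °C) should add a small vinyl group trans to the trityloxymethyl group to give the vinyl lactone F4. Ozonolysis (O3, then Me2S) gives the lactone aldehyde F5. Alcohol 3 is converted (MsCl, LiCl, 2,4,6-collidine, DMF) into the allylic chloride F6. Its allylbarium reagent (BaI2, lithium biphenylide, THF, −78 °C) should attack the aldehyde through its unsubstituted terminus with retention of the E geometry to give the C14-epimeric carbinols F7. Dess–Martin oxidation converges both epimers on ketone 13.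

**3. Step 11.**
- What may go wrong: S-alkylation of the weak nucleophile Ph2S at the β-oxygenated, β-branched primary carbon may be slow. The triflate could then decay by elimination or by participation of the C11=C12 alkene.
- Fallback: it sets out from 16 and comes back at 18, and it forms the last S–C bond at an aryl instead of the alkyl carbon. PhSSPh/PBu3 (Hata-type thioetherification) should give the phenyl sulfide F8. Cu(OAc)2-catalysed S-phenylation with Ph2I+ TfO− (1,2-dichloroethane, 80 °C) should then deliver sulfonium triflate 18.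

Further compounds
F1 | step 12 | (2S,3S)-3-[(1S,3E,7E)-1-(tert-butyldimethylsilyloxy)-3,7-dimethyl-11-oxododeca-3,7-dien-1-yl]-5-oxooxolane-2-carbaldehyde | O=C1C[C@H]([C@@H](O[Si](C)(C)C(C)(C)C)C/C(C)=C/CC/C(C)=C/CCC(C)=O)[C@@H](C=O)O1
F2 | step 12 | (1S,2S,3S,4R,14S,7E,11E)-14-(tert-butyldimethylsilyloxy)-3,4-dihydroxycembra-7,11-dien-16,2-olide | C1C(=O)O[C@H]2[C@H]1[C@@H](O[Si](C)(C)C(C)(C)C)C/C(C)=C/CC/C(C)=C/CC[C@@](C)(O)[C@H]2O
F3 | step 12 | 3-O-methanesulfonate of F2 | C1C(=O)O[C@H]2[C@H]1[C@@H](O[Si](C)(C)C(C)(C)C)C/C(C)=C/CC/C(C)=C/CC[C@@](C)(O)[C@H]2OS(C)(=O)=O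
F4 | step 6 | (4R,5S)-4-ethenyl-5-(trityloxymethyl)oxolan-2-one | O=C1C[C@H](C=C)[C@@H](COC(c2ccccc2)(c2ccccc2)c2ccccc2)O1
F5 | step 6 | (2S,3S)-5-oxo-2-(trityloxymethyl)oxolane-3-carbaldehyde | O=C1C[C@H](C=O)[C@@H](COC(c2ccccc2)(c2ccccc2)c2ccccc2)O1
F6 | step 6 | 2-[(3E,7E)-9-chloro-4,8-dimethylnona-3,7-dien-1-yl]-2-methyl-1,3-dioxolane | ClC/C(C)=C/CC/C(C)=C/CCC1(C)OCCO1
F7 | step 6 | C14-epimeric carbinols (14 and its C14 epimer) | O=C1C[C@H](C(O)C/C(C)=C/CC/C(C)=C/CCC2(C)OCCO2)[C@@H](COC(c2ccccc2)(c2ccccc2)c2ccccc2)O1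
F8 | step 11 | (4S,5S)-4-[(1S,3E,7E)-1-(tert-butyldimethylsilyloxy)-3,7-dimethyl-11-oxododeca-3,7-dien-1-yl]-5-(phenylsulfanylmethyl)oxolan-2-one | O=C1C[C@H]([C@@H](O[Si](C)(C)C(C)(C)C)C/C(C)=C/CC/C(C)=C/CCC(C)=O)[C@@H](CSc2ccccc2)O1
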